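The readings were generated by integration for an exercise; noise was put on by code.

At the time of reading, 12 min after the start, the excess depends on one ratio: left-handed over right-handed product. Both products form with the same coupling partner and free catalyst, each from its own substrate. If each rate is first order in its substrate, that ratio equals the selectivity factor (the rate constant of the left-handed substrate over that of the right-handed one) times the mean left-handed substrate over the mean right-handed substrate up to that time.

in all of them: left-handed substrate 0.011 M; right-handed substrate 0.011 M; free catalyst 0.18 mol%; racemization catalyst 0.66 mol%; added ligand 0.26 mM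

| run | coupling partner | temperature | remark | time |
|---|---|---|---|---|
| spring | 1.5 equiv | −5 °C | run made earlier |  |
| winter | 2.2 equiv | 25 °C | run made earlier |  |
| ochre | 3.00 equiv | 25 °C |  | 12 min |
| teal | 3.00 equiv | 50 °C |  | 12 min |
| green | 3.00 equiv | 0 °C |  | 12 min |

- spring (time / min: left-handed product / %, right-handed product / %, left-handed substrate / %): 6.00: 16.1, 0.5, 34.9; 12.0: 24.6, 1.8, 26.8; 20.0: 32.3, 1.9, 19.8; 25.0: 35.8, 1.8, 16.8; 40.0: 42.4, 3.1, 11.7
- winter (time / min: left-handed product / %, right-handed product / %, left-handed substrate / %): 0.667: 7.0, 0.8, 43.3; 2.00: 17.1, 0.8, 33.1; 3.00: 23.2, 2.3, 28.6; 5.00: 32.3, 3.3, 21.8; 8.00: 39.5, 5.4, 15.8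

(standard deviation of a reading: 0.3 percentage points)

- free catalyst is single-handed; left-handed substrate and right-handed substrate are mirror images of each other, charged as a racemate, each of them at the stated concentration
- an excess is below zero if the other one leads

- the flask that comes out highest in excess of left-handed product over right-handed product, or "all alike" when all lie within 1.5 percentage points (ochre / teal / green / all alike)
- excess of left-handed product over right-handed product at the end, ochre
- excess of left-handed product over right-handed product at the end, teal
- excess of left-handed product over right-handed product at the end, green

The winter run ends at 39.5 % left-handed and 5.4 % right-handed product. Averaging each substrate from its two ends gives a factor of 9.93. But the left-handed substrate falls along a sagging curve, so its two ends overstate the mean. Following the readings, the means are 27.5 % left-handed and 44.6 % right-handed, and the factor becomes 11.9. Another doubt remains: the coupling partner falls, so early minutes, richer in left-handed substrate, count for more, and this reading leans high.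

The spring run, read the same way, has means of 23.3 % and 46.1 %, which gives 27.1 at −5 °C. Drawing the logarithm of the factor straight against degrees gives 23.6 for green and, for teal, a selectivity factor at 50 °C of 5.99. A line in reciprocal temperature would put teal somewhat higher, so this figure leans low.

The substrate ratio of the new flasks is unknown, so the winter value, 0.615, stands in for all three. That gives excesses of 76.0 % for ochre, 57.3 % for teal and 87.1 % for green. With 3.00 equiv of coupling partner, more than the winter run's 2.2 equiv, and 12 min, longer than its 8.00 min, ochre at the winter run's 25 °C and teal, hotter at 50 °C, should run further, so those two figures lean high. Green is colder than the winter run, at 0 °C, so no such lean is claimed for its figure.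

The forecast says green, with 73 %, 64 % and 86 %: “Cold wins at this short time.” For teal it takes a factor of about 8, above the 5.99 reckoned here.

The flasks give green as highest, with 68.4 % for ochre, 51.2 % for teal and 83.9 % for green.

    coupling partner + free catalyst + left-handed substrate → free catalyst + left-handed product (k = 8100 /M²/s, Ea = 18.0 kJ/mol)
    coupling partner + free catalyst + right-handed substrate → free catalyst + right-handed product (k = 720 /M²/s, Ea = 35.0 kJ/mol)
    left-handed substrate + racemization catalyst ⇌ right-handed substrate + racemization catalyst, rate k3*[racemization catalyst]*[left-handed substrate] forward; the back reaction follows from the equilibrium constant (k = 23.0 /M/s, Ea = 53.0 kJ/mol)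
    2 racemization catalyst → spent catalyst (k = 47.0 /M/s, Ea = 49.0 kJ/mol)
    racemization catalyst + added ligand ⇌ idle complex, settled at all times (K = 440 /M, ΔH = −25.0 kJ/mol)
    (constants at 25 °C)

Teal is where the forecast stands furthest off. Its substrates, taken at the start, 6.00 min and 12.0 min with the middle state weighted 4, average 14.1 % and 29.5 %. Their ratio, 0.478, is lower than the winter 0.615, and with 5.99 it gives 48.2 % against 51.2 %. Teal's neighbour with 0.750 equiv of coupling partner ends at 28.8 % left-handed and 39.7 % right-handed substrate. Averaging from the ends gives a ratio of 0.878 and an excess of 68.0 %; the flask gives 69.4 %.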